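## Structural features

Target 14 is a (2S)-flavanone: benzene ring A is fused through C4a and C8a to the dihydropyran-4-one ring C (O1, C2, C3, C4, C4a, C8a), and C2 carries the 3,4-dimethoxyphenyl ring B. Ring A is pentasubstituted, with methoxy groups at C5, C7 and C8, the ring oxygen O1 at C8a and the C4 acyl group at C4a, so that only C6 bears hydrogen. C2 is the only stereocentre and has no stereogenic neighbour; it is benzylic to an electron-rich arene, bonded to O1 and β to the C4 carbonyl. This makes it fragile: base or acid opens ring C by retro-oxa-Michael (E1cB) cleavage of C2–O1 to a 2'-hydroxychalcone, which racemises C2, and acid can also ionise the benzylic C2–O1 bond. The real difficulty is the 5,7,8-oxygen pattern, since arene-based routes must tell C8 from C6 and easily drift to the 5,6,7-isomer, and it must be solved without endangering C2. The key step exploits the fact that, read around ring A, C8a(O1)=C8(O)–C7(O)=C6 is a 1-alkoxy-2,3-dioxygenated butadiene and C4a≡C5(OMe) with the C4 carbonyl is a methoxy ynone. The two are already joined by the four atoms O1–C2–C3–C4, so one intramolecular [4+2] cycloaddition can make ring A and ring C together.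

## Logic of the disconnections

14 ⇒ 12. The two methyl–oxygen bonds at O7 and O8 are cut. These oxygens begin as enol ether oxygens of a diene, and silyl enol ethers are the only ones that can be made from a diketone in one step, so they reach the arene as silyl ethers. The gain is that the ring A pattern is complete in 12. The demand is a methylation that never leaves a basic aryloxide long enough to open ring C, and that avoids diazoalkanes.

12 ⇒ 10 (through 11). After formal return of two hydrogens to C8a and C6, the C4a–C8a and C5–C6 bonds are cut in a retro-[4+2] sense. Both rings A and C open, the arene is replaced by an acyclic dienyl ether ynone, and every ring A substituent is fixed by chain connectivity, so C6 and C8 can no longer be confused. The demands are a (Z)-enol ether, a thermal cycloaddition that outruns decomposition, and an aromatisation that removes hydrogen and keeps O1. Compound 10 itself is kept unchanged; the improvements lie in how it is reached (no diazo compound), in buffering the cycloaddition–oxidation, and in the end game.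

10 ⇒ 7 + 9. The C4–C4a bond between carbonyl and alkyne is cut. This introduces the electrophilic push–pull ynone last, from a robust amide. The demand is single addition of the acetylide and a work-up in which liberated amines cannot add to the ynone. Compound 9 is traced to 8 by double elimination.

7 ⇒ 6. The two O–Si bonds are cut, turning the diene into a vicinal diketone. Each carbonyl has only one enolisable side, which fixes the regiochemistry. The demand is (Z)-geometry at C8a=C8 and no reaction at the amide.

6 ⇒ 5. The two carbonyl groups are traced back to an internal alkyne. The alkyne is an inert, diazo-free placeholder for the diketone. The demand is an oxidation that spares the dimethoxyarene and the benzylic ether C–H.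

5 ⇒ 3 + 4. The O1–C8a ether bond is cut on the C8a side. The partners become a secondary alcohol and a simple propargylic bromide, and the C2–O1 bond is never broken. The demand is etherification without a free alkoxide, because the β-hydroxy amide can undergo retro-aldol cleavage or elimination.

3 ⇒ 2. The C4–N bond is cut, giving the ester. The demand is aminolysis without β-elimination.

2 ⇒ 1. The C2–H bond is cut, giving the β-keto ester. The demand is a catalyst-controlled reduction that sets the only stereocentre as S.

## Other disconnections considered

Alternative 1: The cut is the aryl ether bond O1–C8a. Forward, the bromo diol A1 would be cyclised by an Ullmann-type intramolecular C–O coupling (CuI, 3,4,7,8-tetramethyl-1,10-phenanthroline, Cs2CO3). The C2 alkoxide displaces bromide at C8a to give the flavan-4-ol A2, and a benzylic oxidation would then lead to 14.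
- In favour: the reaction class is established; the C2 configuration is retained because the carbinol oxygen is the nucleophile; the C4 hydroxyl could reach C8a only through a four-membered ring; with C4 at the alcohol level no retro-oxa-Michael path exists under the basic conditions.
- Against: A1 needs a pentasubstituted bromoarene that already has the 5,7,8-pattern with the halogen next to the side chain, so the ring A problem is only moved to arene substitution. The bromide is flanked on both sides on a very electron-rich ring, which should slow oxidative addition to monovalent copper. An oxidation follows the key step.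
- Comparison: on structure it joins ready-made parts whereas the chosen plan creates ring A. On mechanism it is the better plan, since its key step is precedented and 10 → 12 is not. On base tolerance and on needing no late methylation it is also better. On step economy the two are about equal, because what is saved at the key step is spent on the arene.

Alternative 2: The cut lies in ring B, at C1'–C2' and C5'–C6'. Forward, the terminal alkyne A4 and the diene A5 would undergo a cobalt-catalysed neutral [4+2] cycloaddition (CoBr2(dppe), zinc powder, ZnI2) to the 1,4-cyclohexadiene A6, which a quinone dehydrogenation would aromatise to 14.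
- In favour: the cycloaddition of unactivated terminal alkynes with 2,3-disubstituted dienes is a known class; A5 is commercial and symmetric, so ring B raises no regiochemical question; all five methoxy groups are present before the key step; A4 could be reached in few steps from chromone A3 by copper-catalysed enantioselective conjugate alkynylation.
- Against: the construction is spent on the one ring that is available in any form, while ring A must still come from an arene through A3. The stereocentre of A4 is propargylic and β to the ketone, so the Lewis acid ZnI2 may open ring C. The final oxidation must stop short of dehydrogenating C2–C3.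
- Comparison: structurally it is the reverse of the chosen plan (ring B built and ring A bought, against ring A built and ring B bought). Mechanistically it is the safer choice, being precedented. In step economy it is probably the better plan by a few steps, and it is equal in needing one oxidation after the cycloaddition. The chosen plan is better only in solving the ring A pattern instead of presupposing it, and in carrying a less labile C2 up to the key step.

Alternative 3: The cut is C4a–C5, with C8–C8a made just before. Forward, the 6-lithio derivative of glycal A7 would add to the more electrophilic carbonyl of cyclobutenedione A8 to give the 4-hydroxycyclobutenone A9. On heating in xylene, A9 should open (4π electrocyclic) to a dienylketene that closes by 6π electrocyclisation onto C4a and tautomerises to the hydroquinone A10 (Moore rearrangement).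
- In favour: like the chosen plan it builds ring A de novo with substituent positions fixed by connectivity (equal on that point); the reaction type is precedented (better); because C4 is a silyl ether, the phenols can be methylated under base without risk to C2 (better).
- Against: only the C7 methoxy group arrives in place, so methylation of O5 and O8, desilylation and oxidation at C4 must follow. A10 is an air-sensitive hydroquinone. A7 needs two stereocentres, one of which is later destroyed, and its vinylic lithiation competes with deprotonation at the benzylic C2–H. A8 is less accessible than a squarate diester.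
- Comparison: on structure both plans make ring A from an open chain, here by one new C–C bond after an addition, there by two bonds in one step that also closes ring C. On mechanism both are pericyclic, but this one is known. On step economy it is clearly worse, with three steps after the key step against one and a longer approach to A7.

Key step: step 7

Remark on the chemistry: a check of 10 and 12 against 14 shows that no structure needs correcting. C5 of 10 and C2 of 12 and 14 have the same spatial arrangement and the same descriptor (S). The (1Z)-enol ether of 10 is the isomer with O1 cis to the C8 silyloxy group, hence trans to the diene backbone, as the cycloaddition requires. It is assumed that the C8a epimers of 11 and the order of the two desilylation–methylation events in step 8 do not matter.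

Step 1
Reactants: 1 ethyl 3-(3,4-dimethoxyphenyl)-3-oxopropanoate
Product: 2 ethyl (3S)-3-(3,4-dimethoxyphenyl)-3-hydroxypropanoate
Conditions: RuCl[(S,S)-TsDPEN](p-cymene) (0.5 mol%), HCO2H/Et3N (5:2), 40 °C
Reagents that add atoms: none
Why: Noyori-type asymmetric transfer hydrogenation; hydride and proton are delivered through a six-membered transition state in which the aryl group is held by a CH–π contact with the η6-arene, so the (S,S)-ligand should give the (S)-benzylic alcohol as it does for aryl alkyl ketones, and no pressurised hydrogen is needed.

Step 2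
Reactants: 2 ethyl (3S)-3-(3,4-dimethoxyphenyl)-3-hydroxypropanoate
Product: 3 (3S)-3-(3,4-dimethoxyphenyl)-3-hydroxy-N-methoxy-N-methylpropanamide
Conditions: MeNH(OMe)·HCl, i-PrMgCl, THF, −20 → 0 °C
Reagents that add atoms: N,O-dimethylhydroxylamine hydrochloride, CNOC.Cl
Why: Weinreb amide formation by aminolysis of the ester with the chloromagnesium amide; the carbinol is carried as its magnesium alkoxide, which should suppress β-elimination, and the stereocentre is not involved.

Step 3
Reactants: 3 (3S)-3-(3,4-dimethoxyphenyl)-3-hydroxy-N-methoxy-N-methylpropanamide; 4 1-bromobut-2-yne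
Product: 5 (3S)-3-(but-2-yn-1-yloxy)-3-(3,4-dimethoxyphenyl)-N-methoxy-N-methylpropanamide
Conditions: Ag2O, 4 Å MS, CH2Cl2, rt, dark
Reagents that add atoms: none
Why: Silver oxide-mediated (Purdie-type) Williamson etherification; Ag2O activates the propargylic bromide and takes up HBr without a free alkoxide, so retro-aldol cleavage and E1cB elimination of the β-hydroxy amide should be avoided, and the C–O bond at the stereocentre is never broken.

Step 4
Reactants: 5 (3S)-3-(but-2-yn-1-yloxy)-3-(3,4-dimethoxyphenyl)-N-methoxy-N-methylpropanamide
Product: 6 (3S)-3-(3,4-dimethoxyphenyl)-3-(2,3-dioxobutoxy)-N-methoxy-N-methylpropanamide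
Conditions: KMnO4, NaHCO3, MgSO4, acetone/H2O, 0 °C → rt
Reagents that add atoms: potassium permanganate, [K+].[O-][Mn](=O)(=O)=O
Why: Permanganate oxidation of an internal alkyne to a 1,2-diketone through a cyclic manganate ester; the NaHCO3/MgSO4 buffer keeps the medium near neutral so that the diketone should not be cleaved further and the arene, ether and amide stay intact. The alkyne thus serves as a diazo-free equivalent of the vicinal diketone.

Step 5
Reactants: 6 (3S)-3-(3,4-dimethoxyphenyl)-3-(2,3-dioxobutoxy)-N-methoxy-N-methylpropanamide
Product: 7 (3S)-3-{[(1Z)-2,3-bis(tert-butyldimethylsilyloxy)buta-1,3-dien-1-yl]oxy}-3-(3,4-dimethoxyphenyl)-N-methoxy-N-methylpropanamide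
Conditions: TBSOTf, Et3N, CH2Cl2, −78 → 0 °C; Et3N-deactivated silica
Reagents that add atoms: tert-butyldimethylsilyl trifluoromethanesulfonate, CC(C)(C)[Si](C)(C)OS(=O)(=O)C(F)(F)F
Why: Soft enolisation–silylation of both carbonyl groups (silyl triflate/amine); C8 can enolise only toward C8a and C7 only toward the methyl group, so the regiochemistry is fixed. The (Z)-enol ether is expected because it avoids allylic 1,3-strain and corresponds to the stable push–pull mono-enol, and the far less acidic amide α-CH2 should not react at low temperature.

Step 6
Reactants: 7 (3S)-3-{[(1Z)-2,3-bis(tert-butyldimethylsilyloxy)buta-1,3-dien-1-yl]oxy}-3-(3,4-dimethoxyphenyl)-N-methoxy-N-methylpropanamide; 8 chloroacetaldehyde dimethyl acetal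
Product: 10 (5S)-5-{[(1Z)-2,3-bis(tert-butyldimethylsilyloxy)buta-1,3-dien-1-yl]oxy}-5-(3,4-dimethoxyphenyl)-1-methoxypent-1-yn-3-one, via lithium methoxyacetylide 9 (not isolated)
Conditions: 8, LiNEt2 (from Et2NH, n-BuLi; 3 equiv per 8, 8 in slight excess), THF, 0 °C; then 7, −78 → −40 °C; inverse quench into cold aq. NaH2PO4
Reagents that add atoms: none
Why: Double elimination of HCl and methanol from 8 gives acetylide 9, which adds once to the Weinreb amide to form a stable chelated tetrahedral intermediate (Weinreb ketone synthesis). The cold, mildly acidic inverse quench protonates the amines before the electrophilic push–pull ynone is released, and the slight deficit of base leaves no lithium amide to enolise 7.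

Step 7
Reactants: 10 (5S)-5-{[(1Z)-2,3-bis(tert-butyldimethylsilyloxy)buta-1,3-dien-1-yl]oxy}-5-(3,4-dimethoxyphenyl)-1-methoxypent-1-yn-3-one
Product: 12 (2S)-7,8-bis(tert-butyldimethylsilyloxy)-2-(3,4-dimethoxyphenyl)-5-methoxychroman-4-one, via cyclohexa-1,4-diene cycloadduct 11 (not isolated)
Conditions: PhMe (0.01 M), 2,6-di-tert-butyl-4-methylpyridine (0.2 equiv), 100 °C; then DDQ (1.05 equiv), 0 °C, same flask
Reagents that add atoms: none
Why: Proposed new method: on heating, the (Z)-1-alkoxy-2,3-bis(silyloxy)diene of 10 should add across the ynone in a concerted, asynchronous intramolecular [4+2] cycloaddition, the most nucleophilic diene terminus C6 (pushed by O1 and the C7 silyloxy group) bonding to the electrophilic methoxy-bearing carbon C5 while C8a bonds to C4a; the closest known reaction type is the intramolecular Diels–Alder reaction of 2-silyloxy dienes with tethered ynones, followed by quinone dehydrogenation of the 1,4-cyclohexadiene. Ring A closes as the six-membered carbocycle of the cycloaddition itself (bonds C4a–C8a and C5–C6), and ring C closes in the fused, type 1 mode, because the four-atom tether O1–C2–C3–C4 links diene terminus C8a to alkyne carbon C4a and the single bond C4a–C8a completes a six-membered oxacycle with the activating carbonyl inside it. No lasting stereocentre is formed: C8a of 11 arises as a mixture of epimers that is erased on aromatisation, and C2 is a spectator because no acid or base is present that could open the β-alkoxy ketone. DDQ should then abstract the hydride at C8a, which is doubly allylic and bonded to O1, giving a cation stabilised by O1, the C7 silyloxy and the C5 methoxy groups, and loss of the C6 proton gives arene 12. The step needs regiocontrol, which the tether and the matched polarisation of diene and ynone both enforce, and the (Z)-geometry at C8a=C8, which places the tether on the outside of the s-cis diene. It also needs aromatisation by loss of hydrogen and not by loss of O1 from C8a, which is secured by excluding protic acid (hindered pyridine buffer, precipitation of the hydroquinone from toluene) and by one equivalent of oxidant at 0 °C, so that the benzylic C2–H and the silyl ethers are left alone.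

Step 8
Reactants: 12 (2S)-7,8-bis(tert-butyldimethylsilyloxy)-2-(3,4-dimethoxyphenyl)-5-methoxychroman-4-one
Product: 14 (2S)-2-(3,4-dimethoxyphenyl)-5,7,8-trimethoxychroman-4-one, via 8-silyloxy-7-methoxy flavanone 13 (not isolated)
Conditions: MeI (20 equiv), CsF (3 equiv, added in portions), DMF, 0 °C → rt, Ar
Reagents that add atoms: iodomethane, CI
Why: Fluoride-induced cleavage of the aryl silyl ethers with in situ Williamson methylation of each aryloxide; the vinylogous C7 silyl ether should fall first, and because iodomethane is present in large excess from the start every aryloxide is capped within its short lifetime, which keeps the medium too weakly basic for E1cB opening of ring C. This replaces a separate deprotection and a diazoalkane methylation.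

## Compound list

1 | ethyl 3-(3,4-dimethoxyphenyl)-3-oxopropanoate | CCOC(=O)CC(=O)c1ccc(OC)c(OC)c1 | starting material
2 | ethyl (3S)-3-(3,4-dimethoxyphenyl)-3-hydroxypropanoate | CCOC(=O)C[C@H](O)c1ccc(OC)c(OC)c1 | intermediate
3 | (3S)-3-(3,4-dimethoxyphenyl)-3-hydroxy-N-methoxy-N-methylpropanamide | CON(C)C(=O)C[C@H](O)c1ccc(OC)c(OC)c1 | intermediate
4 | 1-bromobut-2-yne | CC#CCBr | starting material
5 | (3S)-3-(but-2-yn-1-yloxy)-3-(3,4-dimethoxyphenyl)-N-methoxy-N-methylpropanamide | CON(C)C(=O)C[C@H](OCC#CC)c1ccc(OC)c(OC)c1 | intermediate
6 | (3S)-3-(3,4-dimethoxyphenyl)-3-(2,3-dioxobutoxy)-N-methoxy-N-methylpropanamide | CON(C)C(=O)C[C@H](OCC(=O)C(C)=O)c1ccc(OC)c(OC)c1 | intermediate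
7 | (3S)-3-{[(1Z)-2,3-bis(tert-butyldimethylsilyloxy)buta-1,3-dien-1-yl]oxy}-3-(3,4-dimethoxyphenyl)-N-methoxy-N-methylpropanamide | CON(C)C(=O)C[C@H](O/C=C(\O[Si](C)(C)C(C)(C)C)C(=C)O[Si](C)(C)C(C)(C)C)c1ccc(OC)c(OC)c1 | intermediate
8 | chloroacetaldehyde dimethyl acetal (2-chloro-1,1-dimethoxyethane) | COC(CCl)OC | starting material
9 | lithium methoxyacetylide | [Li+].[C-]#COC | intermediate
10 | (5S)-5-{[(1Z)-2,3-bis(tert-butyldimethylsilyloxy)buta-1,3-dien-1-yl]oxy}-5-(3,4-dimethoxyphenyl)-1-methoxypent-1-yn-3-one | COc1ccc([C@H](CC(=O)C#COC)O/C=C(\O[Si](C)(C)C(C)(C)C)C(=C)O[Si](C)(C)C(C)(C)C)cc1OC | intermediate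
11 | (2S)-7,8-bis(tert-butyldimethylsilyloxy)-2-(3,4-dimethoxyphenyl)-5-methoxy-2,3,6,8a-tetrahydro-4H-chromen-4-one (both C8a epimers) | COc1ccc([C@@H]2CC(=O)C3=C(OC)CC(O[Si](C)(C)C(C)(C)C)=C(O[Si](C)(C)C(C)(C)C)C3O2)cc1OC | intermediate
12 | (2S)-7,8-bis(tert-butyldimethylsilyloxy)-2-(3,4-dimethoxyphenyl)-5-methoxychroman-4-one | COc1ccc([C@@H]2CC(=O)c3c(OC)cc(O[Si](C)(C)C(C)(C)C)c(O[Si](C)(C)C(C)(C)C)c3O2)cc1OC | intermediate
13 | (2S)-8-(tert-butyldimethylsilyloxy)-2-(3,4-dimethoxyphenyl)-5,7-dimethoxychroman-4-one | COc1ccc([C@@H]2CC(=O)c3c(OC)cc(OC)c(O[Si](C)(C)C(C)(C)C)c3O2)cc1OC | intermediate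
14 | (2S)-2-(3,4-dimethoxyphenyl)-5,7,8-trimethoxychroman-4-one | COc1ccc([C@@H]2CC(=O)c3c(OC)cc(OC)c(OC)c3O2)cc1OC | target

## Step count and least certain steps

Total step count: 8. Longest linear sequence: 8 steps (1 → 14); 4 and 8 are commercial and enter directly.

Step 7 (key step, proposed new method). Three things may go wrong. The cycloaddition may be slower than thermal decay of the push–pull ynone or acid-triggered hydrolysis of the silyl enol ethers. The adduct may aromatise by expulsion of O1 from C8a, which opens ring C, instead of by dehydrogenation. The oxidant may go on to abstract the benzylic C2–H. All three stem from the adduct being an electron-rich, doubly allylic ether for which no precedent exists.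

Fallback, known chemistry only, with ring A taken from an arene; it sets out from 1 and returns at 14. Transfer hydrogenation of 1 with the mirror-image catalyst RuCl[(R,R)-TsDPEN](p-cymene) would give ethyl (3R)-3-(3,4-dimethoxyphenyl)-3-hydroxypropanoate F1. This is converted as in step 2 into (3R)-3-(3,4-dimethoxyphenyl)-3-hydroxy-N-methoxy-N-methylpropanamide F2 and silylated (TBSCl, imidazole) to (3R)-3-(tert-butyldimethylsilyloxy)-3-(3,4-dimethoxyphenyl)-N-methoxy-N-methylpropanamide F3. Lithiation of commercial 1,2,3,5-tetramethoxybenzene (n-BuLi, TMEDA) at its only kind of ring C–H gives 2,3,4,6-tetramethoxyphenyllithium F4, which adds to F3 to give (3R)-3-(tert-butyldimethylsilyloxy)-3-(3,4-dimethoxyphenyl)-1-(2,3,4,6-tetramethoxyphenyl)propan-1-one F5. Chelation-controlled mono-demethylation with BCl3 at −78 °C is expected to remove the methyl group of the ortho-methoxy group that is flanked by a second methoxy group, giving (3R)-3-(tert-butyldimethylsilyloxy)-3-(3,4-dimethoxyphenyl)-1-(2-hydroxy-3,4,6-trimethoxyphenyl)propan-1-one F6. Desilylation (HF·pyridine) gives (3R)-3-(3,4-dimethoxyphenyl)-3-hydroxy-1-(2-hydroxy-3,4,6-trimethoxyphenyl)propan-1-one F7. Intramolecular Mitsunobu etherification (PPh3, DIAD, toluene, 0 °C) closes ring C with inversion at the carbinol carbon to 14. The weak points of this fallback are the choice between the two ortho-methoxy groups and partial ionisation of the electron-rich benzylic alcohol during the Mitsunobu step.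

Step 6. Liberated diethylamine or N,O-dimethylhydroxylamine may add to the push–pull ynone during the quench, or enolisation toward C4 may expel the dienyl oxide from C5; both follow from the high electrophilicity of the alkoxy ynone and the β-alkoxy ketone motif.

Fallback; it sets out from 7 and returns at 10. Reduction of 7 with i-Bu2AlH at −78 °C would give (3S)-3-{[(1Z)-2,3-bis(tert-butyldimethylsilyloxy)buta-1,3-dien-1-yl]oxy}-3-(3,4-dimethoxyphenyl)propanal F8, used crude. Addition of 9 at −78 °C gives (5S)-5-{[(1Z)-2,3-bis(tert-butyldimethylsilyloxy)buta-1,3-dien-1-yl]oxy}-5-(3,4-dimethoxyphenyl)-1-methoxypent-1-yn-3-ol F9 as a mixture of C3 epimers. Oxidation with activated MnO2 in CH2Cl2 then forms 10 under neutral, amine-free conditions.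

Step 4. Over-oxidation may cleave the C7–C8 bond of the diketone or attack the benzylic ether C–H, because permanganate is not fully selective once the alkyne is consumed.

Fallback; it sets out from 5 and returns at 6. Semihydrogenation of 5 (H2, Pd/CaCO3 poisoned with Pb(OAc)2, quinoline) would give (3S)-3-[(2Z)-but-2-en-1-yloxy]-3-(3,4-dimethoxyphenyl)-N-methoxy-N-methylpropanamide F10. Dihydroxylation (K2OsO2(OH)4 cat., N-methylmorpholine N-oxide) gives (3S)-3-(2,3-dihydroxybutoxy)-3-(3,4-dimethoxyphenyl)-N-methoxy-N-methylpropanamide F11, as a mixture at the diol carbons that is of no consequence. Double Swern oxidation [(COCl)2, DMSO, Et3N, −78 °C] gives 6.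

Step 5. The double enolisation may be incomplete or unselective: E/Z scrambling at C8a=C8, Lewis acid-promoted Mukaiyama-type self-condensation of the diketone, or silylation at the amide α-carbon followed by β-elimination.

Fallback, two separately controlled enolisations with an isolable intermediate; it sets out from 6 and returns at 7. Compound 6, which should sit largely as its push–pull enol toward C8a, is O-silylated under mild conditions (TBSCl, imidazole, DMF) to (3S)-3-{[(1Z)-2-(tert-butyldimethylsilyloxy)-3-oxobut-1-en-1-yl]oxy}-3-(3,4-dimethoxyphenyl)-N-methoxy-N-methylpropanamide F12. Its geometry is under thermodynamic control (O1 trans to the acetyl group) and it can be purified. Kinetic enolisation of the remaining methyl ketone (LiN(SiMe3)2, TBSCl, THF, −78 °C) then gives 7.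

Step 8. Fluoride or aryloxide may trigger retro-oxa-Michael opening of ring C; the opened phenoxide would be methylated to a chalcone (loss of material), and any reclosure would erode the configuration at C2.

Fallback, which removes the carbonyl that makes the opening possible; it sets out from 12 and returns at 14. Reduction of 12 (NaBH4, CeCl3, THF/MeOH, −40 °C) would give (2S,4S)-7,8-bis(tert-butyldimethylsilyloxy)-2-(3,4-dimethoxyphenyl)-5-methoxychroman-4-ol F13. The same CsF/MeI treatment, now without any elimination pathway, gives (2S,4S)-2-(3,4-dimethoxyphenyl)-5,7,8-trimethoxychroman-4-ol F14. Oxidation with Dess–Martin periodinane buffered with NaHCO3 returns the ketone 14.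

## Further compounds

F1 | step 7 | ethyl (3R)-3-(3,4-dimethoxyphenyl)-3-hydroxypropanoate | CCOC(=O)C[C@@H](O)c1ccc(OC)c(OC)c1
F2 | step 7 | (3R)-3-(3,4-dimethoxyphenyl)-3-hydroxy-N-methoxy-N-methylpropanamide | CON(C)C(=O)C[C@@H](O)c1ccc(OC)c(OC)c1
F3 | step 7 | (3R)-3-(tert-butyldimethylsilyloxy)-3-(3,4-dimethoxyphenyl)-N-methoxy-N-methylpropanamide | CON(C)C(=O)C[C@@H](O[Si](C)(C)C(C)(C)C)c1ccc(OC)c(OC)c1
F4 | step 7 | 2,3,4,6-tetramethoxyphenyllithium | [Li]c1c(OC)cc(OC)c(OC)c1OC
F5 | step 7 | (3R)-3-(tert-butyldimethylsilyloxy)-3-(3,4-dimethoxyphenyl)-1-(2,3,4,6-tetramethoxyphenyl)propan-1-one | O=C(C[C@@H](O[Si](C)(C)C(C)(C)C)c1ccc(OC)c(OC)c1)c1c(OC)cc(OC)c(OC)c1OC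
F6 | step 7 | (3R)-3-(tert-butyldimethylsilyloxy)-3-(3,4-dimethoxyphenyl)-1-(2-hydroxy-3,4,6-trimethoxyphenyl)propan-1-one | O=C(C[C@@H](O[Si](C)(C)C(C)(C)C)c1ccc(OC)c(OC)c1)c1c(OC)cc(OC)c(OC)c1O
F7 | step 7 | (3R)-3-(3,4-dimethoxyphenyl)-3-hydroxy-1-(2-hydroxy-3,4,6-trimethoxyphenyl)propan-1-one | O=C(C[C@@H](O)c1ccc(OC)c(OC)c1)c1c(OC)cc(OC)c(OC)c1O
F8 | step 6 | (3S)-3-{[(1Z)-2,3-bis(tert-butyldimethylsilyloxy)buta-1,3-dien-1-yl]oxy}-3-(3,4-dimethoxyphenyl)propanal | COc1ccc([C@H](CC=O)O/C=C(\O[Si](C)(C)C(C)(C)C)C(=C)O[Si](C)(C)C(C)(C)C)cc1OC
F9 | step 6 | (5S)-5-{[(1Z)-2,3-bis(tert-butyldimethylsilyloxy)buta-1,3-dien-1-yl]oxy}-5-(3,4-dimethoxyphenyl)-1-methoxypent-1-yn-3-ol (C3 epimers) | COc1ccc([C@H](CC(O)C#COC)O/C=C(\O[Si](C)(C)C(C)(C)C)C(=C)O[Si](C)(C)C(C)(C)C)cc1OC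
F10 | step 4 | (3S)-3-[(2Z)-but-2-en-1-yloxy]-3-(3,4-dimethoxyphenyl)-N-methoxy-N-methylpropanamide | CON(C)C(=O)C[C@H](OC/C=C\C)c1ccc(OC)c(OC)c1
F11 | step 4 | (3S)-3-(2,3-dihydroxybutoxy)-3-(3,4-dimethoxyphenyl)-N-methoxy-N-methylpropanamide (mixture at the diol carbons) | CON(C)C(=O)C[C@H](OCC(O)C(C)O)c1ccc(OC)c(OC)c1
F12 | step 5 | (3S)-3-{[(1Z)-2-(tert-butyldimethylsilyloxy)-3-oxobut-1-en-1-yl]oxy}-3-(3,4-dimethoxyphenyl)-N-methoxy-N-methylpropanamide | CON(C)C(=O)C[C@H](O/C=C(\O[Si](C)(C)C(C)(C)C)C(C)=O)c1ccc(OC)c(OC)c1
F13 | step 8 | (2S,4S)-7,8-bis(tert-butyldimethylsilyloxy)-2-(3,4-dimethoxyphenyl)-5-methoxychroman-4-ol | COc1ccc([C@@H]2C[C@H](O)c3c(OC)cc(O[Si](C)(C)C(C)(C)C)c(O[Si](C)(C)C(C)(C)C)c3O2)cc1OC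
F14 | step 8 | (2S,4S)-2-(3,4-dimethoxyphenyl)-5,7,8-trimethoxychroman-4-ol | COc1ccc([C@@H]2C[C@H](O)c3c(OC)cc(OC)c(OC)c3O2)cc1OC
A1 | alternative 1 | (1S,3S)-1-(2-bromo-3,4,6-trimethoxyphenyl)-3-(3,4-dimethoxyphenyl)propane-1,3-diol | COc1ccc([C@@H](O)C[C@H](O)c2c(OC)cc(OC)c(OC)c2Br)cc1OC
A2 | alternative 1 | (2S,4S)-2-(3,4-dimethoxyphenyl)-5,7,8-trimethoxychroman-4-ol | COc1ccc([C@@H]2C[C@H](O)c3c(OC)cc(OC)c(OC)c3O2)cc1OC
A3 | alternative 2 | 5,7,8-trimethoxy-4H-chromen-4-one | O=c1ccoc2c(OC)c(OC)cc(OC)c12
A4 | alternative 2 | (2S)-2-ethynyl-5,7,8-trimethoxychroman-4-one | C#C[C@@H]1CC(=O)c2c(OC)cc(OC)c(OC)c2O1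
A5 | alternative 2 | 2,3-dimethoxybuta-1,3-diene | COC(=C)C(=C)OC
A6 | alternative 2 | (2S)-2-(4,5-dimethoxycyclohexa-1,4-dien-1-yl)-5,7,8-trimethoxychroman-4-one | COC1=C(OC)CC(=CC1)[C@@H]2CC(=O)c3c(OC)cc(OC)c(OC)c3O2
A7 | alternative 3 | (2S,4S)-4-(tert-butyldimethylsilyloxy)-2-(3,4-dimethoxyphenyl)-3,4-dihydro-2H-pyran | COc1ccc([C@@H]2C[C@H](O[Si](C)(C)C(C)(C)C)C=CO2)cc1OC
A8 | alternative 3 | 3-methoxycyclobut-3-ene-1,2-dione | COC1=CC(=O)C1=O
A9 | alternative 3 | 4-[(2S,4S)-4-(tert-butyldimethylsilyloxy)-2-(3,4-dimethoxyphenyl)-3,4-dihydro-2H-pyran-6-yl]-4-hydroxy-3-methoxycyclobut-2-en-1-one (both carbinol epimers) | COc1ccc([C@@H]2C[C@H](O[Si](C)(C)C(C)(C)C)C=C(O2)C3(O)C(OC)=CC3=O)cc1OC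
A10 | alternative 3 | (2S,4S)-4-(tert-butyldimethylsilyloxy)-2-(3,4-dimethoxyphenyl)-7-methoxychroman-5,8-diol | COc1ccc([C@@H]2C[C@H](O[Si](C)(C)C(C)(C)C)c3c(O)cc(OC)c(O)c3O2)cc1OC
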